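**Strategy.** Everything rests on cutting the C6–C1′ bond together with a temporary O5–acyl bond, so that the complete 3-substituted hexanoic acid chain arrives as (E)-hex-2-enal. The feature exploited is C6, the central carbon of the cyclic 1,3-dicarbonyl unit (C5 enol, C7 ketone) in the dearomatised carbocycle, ring A, of the chromanedione. Under oxidative carbene catalysis it adds to the β-carbon of the enal-derived acyl azolium while O5 is acylated, so one operation forms the C6–C1′ bond, the C1′ stereocentre and an enol δ-lactone that mild base later opens. The precursor is the fully assembled dearomatised core, C8 quaternary with both side chains in place and C6–H free.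

Key step: step 13

Numbering: chromanone numbering (O1, C2, C3, C4, C4a, C5–C8, C8a); C1′ is the side-chain CH; ring A is the carbocycle C4a–C8a.

Remark: only one CH2 lies between C8 and the cyclobutane, so the C8 electrophile must be the ten-carbon aldehyde 14; the keto aldehyde from direct cleavage of pinene would be one carbon too long, and the route through verbenone and cis-pinononic acid excises pinene C3.

Assumption: the sense of induction of two of the chiral catalysts (quinine in step 2, the (R,R) bisphosphine in step 11) is taken by analogy with related substrates; the antipode or pseudo-enantiomer (quinidine for quinine) is available for each should the opposite sense be found. The triazolium in step 13 is available as either enantiomer, and one calibration run settles the choice.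

Step 1
Reactants: 1 phloroglucinol; 2 tigloyl chloride
Product: 3 (E)-2-methyl-1-(2,4,6-trihydroxyphenyl)but-2-en-1-one
Conditions: AlCl3, PhNO2, 0 °C to rt; then ice/aq. HCl
Reagents that add atoms: none
Why: Friedel–Crafts C-acylation of the symmetrical, highly nucleophilic triphenol should stop after one acylation because the ketone deactivates the ring, and at low temperature the product is quenched before the enone can cyclise.

Step 2
Reactants: 3 (E)-2-methyl-1-(2,4,6-trihydroxyphenyl)but-2-en-1-one
Product: 4 (2R,3S)-5,7-dihydroxy-2,3-dimethylchroman-4-one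
Conditions: quinine (20 mol%), PhCl, rt
Reagents that add atoms: none
Why: Alkaloid-catalysed intramolecular oxa-Michael addition, in which quinine ion-pairs with the phenoxide so that an ortho oxygen adds to one face of the tigloyl β-carbon and sets C2 as (R), while kinetic protonation of the resulting enol at C3 gives the cis (3S) isomer, as known for o-tigloylphenols.

Step 3
Reactants: 4 (2R,3S)-5,7-dihydroxy-2,3-dimethylchroman-4-one
Product: 5 (2R,3S)-7-[(tert-butyldimethylsilyl)oxy]-5-hydroxy-2,3-dimethylchroman-4-one
Conditions: TBSCl, imidazole, DMF, 0 °C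
Reagents that add atoms: tert-butyldimethylsilyl chloride, CC(C)(C)[Si](C)(C)Cl
Why: Chemoselective phenol silylation, which should take only the free 7-OH because the 5-OH is locked in a hydrogen bond to the C4 carbonyl.

Step 4
Reactants: 5 (2R,3S)-7-[(tert-butyldimethylsilyl)oxy]-5-hydroxy-2,3-dimethylchroman-4-one
Product: 7 (2R,3S)-6-bromo-5,7-dihydroxy-2,3-dimethylchroman-4-one, via bromo silyl ether 6 (not isolated)
Conditions: NBS (1.0 equiv), DMF, 0 °C; then KHF2, MeOH, rt
Reagents that add atoms: N-bromosuccinimide, O=C1CCC(=O)N1Br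
Why: Electrophilic aromatic bromination of a 5-hydroxy-7-oxygenated chromanone should take place ortho to the free, chelated 5-OH, that is at C6, as is usual for halogenation of 5-hydroxy-7-alkoxy chromanones and flavones, and the labile aryl silyl ether is then cleaved by bifluoride.

Step 5
Reactants: 8 (1R,5R)-(+)-α-pinene
Product: 9 (1R,5R)-(+)-verbenone
Conditions: t-BuOOH (70% aq.), CrO3 (5 mol%), CH2Cl2, rt
Reagents that add atoms: tert-butyl hydroperoxide, CC(C)(C)OO
Why: Chromium-catalysed allylic C–H oxidation should convert the ring CH2 next to the trisubstituted alkene into the enone carbonyl without touching the bridgehead stereocentres.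

Step 6
Reactants: 9 (1R,5R)-(+)-verbenone
Product: 11 (1R,3S)-3-acetyl-2,2-dimethylcyclobutane-1-carboxylic acid, via keto acid 10 (not isolated)
Conditions: RuCl3·xH2O (2 mol%), NaIO4 (4.5 equiv), MeCN/EtOAc/H2O, rt
Reagents that add atoms: sodium periodate, [Na+].[O-]I(=O)(=O)=O; water, O
Why: RuO4 formed in situ cleaves the enone C=C bond (oxidative alkene cleavage) to the α-keto acid 10, which periodate decarboxylates oxidatively, so that pinene C3 is lost as CO2 and the two untouched ring stereocentres stay cis.

Step 7
Reactants: 11 (1R,3S)-3-acetyl-2,2-dimethylcyclobutane-1-carboxylic acid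
Product: 12 (1R,3R)-2,2-dimethyl-3-(prop-1-en-2-yl)cyclobutane-1-carboxylic acid
Conditions: Ph3PCH3Br, KOt-Bu, THF, 0 °C to rt; then 1 M HCl
Reagents that add atoms: methyltriphenylphosphonium bromide, C[P+](c1ccccc1)(c1ccccc1)c1ccccc1.[Br-]
Why: Wittig methylenation, in which the non-stabilised ylide converts the methyl ketone into the isopropenyl group while the carboxylate is inert, and because carbonyl addition outpaces enolisation toward the ring CH the cis relationship should be kept.

Step 8
Reactants: 12 (1R,3R)-2,2-dimethyl-3-(prop-1-en-2-yl)cyclobutane-1-carboxylic acid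
Product: 13 [(1R,3R)-2,2-dimethyl-3-(prop-1-en-2-yl)cyclobutyl]methanol
Conditions: LiAlH4, THF, 0 °C to rt; then H2O
Reagents that add atoms: none
Why: Hydride reduction of the carboxylic acid to the primary alcohol, which leaves the isolated 1,1-disubstituted alkene and the ring stereocentres untouched.

Step 9
Reactants: 13 [(1R,3R)-2,2-dimethyl-3-(prop-1-en-2-yl)cyclobutyl]methanol
Product: 14 (1R,3R)-2,2-dimethyl-3-(prop-1-en-2-yl)cyclobutane-1-carbaldehyde
Conditions: TEMPO (10 mol%), PhI(OAc)2, CH2Cl2, rt
Reagents that add atoms: none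
Why: Oxoammonium (TEMPO) oxidation of the primary alcohol stops at the aldehyde under near-neutral conditions, so the α-stereocentre should not epimerise and the alkene is untouched.

Step 10
Reactants: 7 (2R,3S)-6-bromo-5,7-dihydroxy-2,3-dimethylchroman-4-one; 14 (1R,3R)-2,2-dimethyl-3-(prop-1-en-2-yl)cyclobutane-1-carbaldehyde
Product: 16 (2R,3S)-6-bromo-8-{[(1S,3R)-2,2-dimethyl-3-(prop-1-en-2-yl)cyclobutyl]methyl}-5,7-dihydroxy-2,3-dimethylchroman-4-one, via ortho-quinone methide 15 (not isolated)
Conditions: L-proline (20 mol%), Hantzsch ester (1.3 equiv), CH2Cl2, 0 °C to rt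
Reagents that add atoms: none
Why: Three-component reductive alkylation, in which proline-mediated Knoevenagel-type condensation of 14 at C8, the only unsubstituted nucleophilic ring carbon now that C6 carries bromine, gives ortho-quinone methide 15, which is reduced at once by conjugate hydride transfer from the dihydropyridine, a reductant that leaves the C4 ketone and the alkene alone.

Step 11
Reactants: 16 (2R,3S)-6-bromo-8-{[(1S,3R)-2,2-dimethyl-3-(prop-1-en-2-yl)cyclobutyl]methyl}-5,7-dihydroxy-2,3-dimethylchroman-4-one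
Product: 17 (2R,3S,8R)-6-bromo-8-{[(1S,3R)-2,2-dimethyl-3-(prop-1-en-2-yl)cyclobutyl]methyl}-5-hydroxy-2,3-dimethyl-8-(3-methylbut-2-en-1-yl)-2,3-dihydro-4H-chromene-4,7(8H)-dione
Conditions: Pd2(dba)3·CHCl3 (2.5 mol%), (1R,2R)-N,N′-bis[2-(diphenylphosphino)benzoyl]cyclohexane-1,2-diamine (7.5 mol%), tert-butyl (3-methylbut-2-en-1-yl) carbonate (1.3 equiv), THF, 0 °C to rt
Reagents that add atoms: tert-butyl (3-methylbut-2-en-1-yl) carbonate, CC(C)=CCOC(=O)OC(C)(C)C
Why: Tsuji–Trost-type asymmetric allylic alkylation run as a dearomatising C-alkylation, in which the tert-butoxide released on ionisation of the carbonate forms the phenoxide of 16, whose alkyl-bearing C8 (C6 being shielded and deactivated by bromine, and any O-prenyl ether re-ionising under zerovalent palladium) attacks the unsubstituted terminus of the π-prenyl complex inside the chiral bisphosphine pocket, which differentiates the two faces of the planar nucleophile and should set the quaternary C8 as (R).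

Step 12
Reactants: 17 (2R,3S,8R)-6-bromo-8-{[(1S,3R)-2,2-dimethyl-3-(prop-1-en-2-yl)cyclobutyl]methyl}-5-hydroxy-2,3-dimethyl-8-(3-methylbut-2-en-1-yl)-2,3-dihydro-4H-chromene-4,7(8H)-dione
Product: 18 (2R,3S,8R)-8-{[(1S,3R)-2,2-dimethyl-3-(prop-1-en-2-yl)cyclobutyl]methyl}-5-hydroxy-2,3-dimethyl-8-(3-methylbut-2-en-1-yl)-2,3-dihydro-4H-chromene-4,7(8H)-dione
Conditions: Zn dust, AcOH/THF, 0 °C to rt
Reagents that add atoms: none
Why: Reductive dehalogenation of an α-halo carbonyl compound, in which zinc reduces the doubly activated C6–Br bond of the 2-bromo-1,3-dicarbonyl unit to the zinc enolate that acetic acid protonates, while the isolated alkenes and all stereocentres are untouched.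

Step 13
Reactants: 18 (2R,3S,8R)-8-{[(1S,3R)-2,2-dimethyl-3-(prop-1-en-2-yl)cyclobutyl]methyl}-5-hydroxy-2,3-dimethyl-8-(3-methylbut-2-en-1-yl)-2,3-dihydro-4H-chromene-4,7(8H)-dione; 19 (E)-hex-2-enal
Product: 20 O5 enol δ-lactone of 21 with (S) configuration at C1′ (3,4-dihydro-2H-pyran-2-one ring O5–C(=O)–CH2–C1′(propyl)–C6=C5 fused to ring A)
Conditions: cis-2-mesityl-5a,10b-dihydro-4H,6H-indeno[2,1-b][1,2,4]triazolo[4,3-d][1,4]oxazin-2-ium tetrafluoroborate (10 mol%, the enantiomer selected for (S) at C1′), i-Pr2NEt (1.5 equiv), 3,3′,5,5′-tetra-tert-butyl-4,4′-diphenoquinone (1.2 equiv), 4 Å MS, THF, rt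
Reagents that add atoms: none
Why: The carbene adds to 19 to give the Breslow intermediate, which the diphenoquinone oxidises to the α,β-unsaturated acyl azolium; C6 of the enolate of 18 then adds to its β-carbon (directly, or by O-acylation and [3,3] shift), the azolium enolate is protonated, and the C5 enol oxygen attacks the acyl azolium carbonyl, freeing the carbene. The closest known reaction type is the oxidative carbene-catalysed [3+3] annulation of enals with cyclic 1,3-diketones and 4-hydroxycoumarin-type enols to 3,4-dihydropyran-2-ones. The one new ring, the six-membered enol lactone, closes by 6-exo-trig acyl substitution. The one new stereocentre, C1′, is set by the selected catalyst enantiomer, whose fused indane shields one face of the acyl azolium so that C6 should bond to the Si face of the β-carbon and give (S), independently of the remote C2, C3 and C8 centres. The step needs carbon selectivity for C6, which the substrate secures because C6 is the only enolisable carbon of ring A (C8 is quaternary, C4a fully substituted) and the amine-buffered medium does not deprotonate C3–H; acylation at the alternative C7 oxygen would not matter, since the same acid results in step 14.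

Step 14
Reactants: 20 O5 enol δ-lactone
Product: 21 (3S)-3-[(2R,3S,8R)-8-{[(1S,3R)-2,2-dimethyl-3-(prop-1-en-2-yl)cyclobutyl]methyl}-5-hydroxy-2,3-dimethyl-8-(3-methylbut-2-en-1-yl)-4,7-dioxo-3,4,7,8-tetrahydro-2H-chromen-6-yl]hexanoic acid
Conditions: LiOH·H2O (3 equiv), THF/H2O, 0 °C; then 0.5 M HCl to pH 3, 0 °C
Reagents that add atoms: lithium hydroxide (aqueous), [Li+].[OH-]
Why: Saponification of an enol ester (a vinylogous anhydride), in which hydroxide attacks the lactone carbonyl and expels the stabilised enolate of the ring A 1,3-dicarbonyl, acidification then giving the acid and the C5 enol, and at 0 °C neither C1′, which is not α to a carbonyl, nor C3 of the electron-rich dianion should epimerise.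

**Compound list**

1 | phloroglucinol | Oc1cc(O)cc(O)c1 | starting material
2 | tigloyl chloride, (E)-2-methylbut-2-enoyl chloride | C/C=C(\C)C(=O)Cl | starting material
3 | (E)-2-methyl-1-(2,4,6-trihydroxyphenyl)but-2-en-1-one | C/C=C(\C)C(=O)c1c(O)cc(O)cc1O | intermediate
4 | (2R,3S)-5,7-dihydroxy-2,3-dimethylchroman-4-one (cis) | Oc1cc(O)c2c(c1)O[C@H](C)[C@H](C)C2=O | intermediate
5 | (2R,3S)-7-[(tert-butyldimethylsilyl)oxy]-5-hydroxy-2,3-dimethylchroman-4-one | CC(C)(C)[Si](C)(C)Oc1cc(O)c2c(c1)O[C@H](C)[C@H](C)C2=O | intermediate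
6 | (2R,3S)-6-bromo-7-[(tert-butyldimethylsilyl)oxy]-5-hydroxy-2,3-dimethylchroman-4-one (not isolated) | CC(C)(C)[Si](C)(C)Oc1c(Br)c(O)c2c(c1)O[C@H](C)[C@H](C)C2=O | intermediate
7 | (2R,3S)-6-bromo-5,7-dihydroxy-2,3-dimethylchroman-4-one | Oc1c(Br)c(O)c2c(c1)O[C@H](C)[C@H](C)C2=O | intermediate
8 | (1R,5R)-(+)-α-pinene | CC1=CC[C@@H]2C[C@H]1C2(C)C | starting material
9 | (1R,5R)-(+)-verbenone, (1R,5R)-4,6,6-trimethylbicyclo[3.1.1]hept-3-en-2-one | CC1=CC(=O)[C@@H]2C[C@H]1C2(C)C | intermediate
10 | 2-[(1R,3S)-3-acetyl-2,2-dimethylcyclobutyl]-2-oxoacetic acid (not isolated) | CC(=O)[C@H]1C[C@@H](C(=O)C(=O)O)C1(C)C | intermediate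
11 | (1R,3S)-3-acetyl-2,2-dimethylcyclobutane-1-carboxylic acid (cis-pinononic acid) | CC(=O)[C@H]1C[C@@H](C(=O)O)C1(C)C | intermediate
12 | (1R,3R)-2,2-dimethyl-3-(prop-1-en-2-yl)cyclobutane-1-carboxylic acid | C=C(C)[C@H]1C[C@@H](C(=O)O)C1(C)C | intermediate
13 | [(1R,3R)-2,2-dimethyl-3-(prop-1-en-2-yl)cyclobutyl]methanol | C=C(C)[C@H]1C[C@@H](CO)C1(C)C | intermediate
14 | (1R,3R)-2,2-dimethyl-3-(prop-1-en-2-yl)cyclobutane-1-carbaldehyde | C=C(C)[C@H]1C[C@@H](C=O)C1(C)C | intermediate
15 | (2R,3S)-6-bromo-8-{[(1S,3R)-2,2-dimethyl-3-(prop-1-en-2-yl)cyclobutyl]methylidene}-5-hydroxy-2,3-dimethyl-2,3-dihydro-4H-chromene-4,7(8H)-dione, ortho-quinone methide, alkene geometry not fixed (not isolated) | C=C(C)[C@H]1C[C@@H](C=C2C(=O)C(Br)=C(O)C3=C2O[C@H](C)[C@H](C)C3=O)C1(C)C | intermediate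
16 | (2R,3S)-6-bromo-8-{[(1S,3R)-2,2-dimethyl-3-(prop-1-en-2-yl)cyclobutyl]methyl}-5,7-dihydroxy-2,3-dimethylchroman-4-one | C=C(C)[C@H]1C[C@@H](Cc2c(O)c(Br)c(O)c3c2O[C@H](C)[C@H](C)C3=O)C1(C)C | intermediate
17 | (2R,3S,8R)-6-bromo-8-{[(1S,3R)-2,2-dimethyl-3-(prop-1-en-2-yl)cyclobutyl]methyl}-5-hydroxy-2,3-dimethyl-8-(3-methylbut-2-en-1-yl)-2,3-dihydro-4H-chromene-4,7(8H)-dione | C=C(C)[C@H]1C[C@@H](C[C@@]2(CC=C(C)C)C(=O)C(Br)=C(O)C3=C2O[C@H](C)[C@H](C)C3=O)C1(C)C | intermediate
18 | (2R,3S,8R)-8-{[(1S,3R)-2,2-dimethyl-3-(prop-1-en-2-yl)cyclobutyl]methyl}-5-hydroxy-2,3-dimethyl-8-(3-methylbut-2-en-1-yl)-2,3-dihydro-4H-chromene-4,7(8H)-dione (dearomatised core, C6–H) | C=C(C)[C@H]1C[C@@H](C[C@@]2(CC=C(C)C)C(=O)C=C(O)C3=C2O[C@H](C)[C@H](C)C3=O)C1(C)C | intermediate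
19 | (E)-hex-2-enal | CCC/C=C/C=O | starting material
20 | O5 enol δ-lactone of 21: side-chain carboxyl esterified with the C5 enol oxygen, (S) at C1′, otherwise (2R,3S,8R) and (1S,3R) as in 18 | C=C(C)[C@H]1C[C@@H](C[C@@]2(CC=C(C)C)C(=O)C4=C(OC(=O)C[C@@H]4CCC)C3=C2O[C@H](C)[C@H](C)C3=O)C1(C)C | intermediate
21 | (3S)-3-[(2R,3S,8R)-8-{[(1S,3R)-2,2-dimethyl-3-(prop-1-en-2-yl)cyclobutyl]methyl}-5-hydroxy-2,3-dimethyl-8-(3-methylbut-2-en-1-yl)-4,7-dioxo-3,4,7,8-tetrahydro-2H-chromen-6-yl]hexanoic acid | C=C(C)[C@H]1C[C@@H](C[C@@]2(CC=C(C)C)C(=O)C([C@@H](CCC)CC(=O)O)=C(O)C3=C2O[C@H](C)[C@H](C)C3=O)C1(C)C | target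

**Totals.** Total step count: 14. Longest linear sequence: 10 steps (steps 5–9 from 8, then steps 10–14); the other branch (steps 1–4, then 10–14) is 9 steps.

**Steps most likely to fail**

Step 13. The hindered, strongly acidic enol of 18 may add to the acyl azolium too slowly, so that the acyl azolium is lost to acylation of the biphenol by-product or to hydrolysis; facial control at C1′ may also be incomplete, and the remote stereocentres give no help. Fallback, setting out from 18 (with 19) and rejoining at 20: iminium catalysis with (R)-2-[diphenyl(trimethylsilyloxy)methyl]pyrrolidine and benzoic acid in CH2Cl2 at 0 °C effects the Michael addition of C6 to the enal. The adduct closes through O5 to the cyclic hemiacetal, lactol F1. Oxidation of the lactol (TEMPO, PhI(OAc)2, CH2Cl2) then gives 20. The catalyst antipode is used if the opposite face is exposed.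

Step 11. The two faces of the flat phenoxide may be discriminated insufficiently, or alkylation may occur at O7 or at the bromine-bearing C6 instead of C8. Fallback, setting out from 16 and rejoining at 17: alkylation under asymmetric phase-transfer catalysis (prenyl bromide, N-(9-anthracenylmethyl)cinchoninium or -cinchonidinium bromide with the pseudo-enantiomer chosen for (R) at C8, solid Cs2CO3, toluene, −40 °C). This replaces the palladium π-prenyl electrophile by an SN2 process in which the chiral ammonium counter-ion controls the face. It makes no new compound (F0), and a minor C8 epimer, being a diastereomer, would be removed by chromatography.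

Step 10. Condensation of the α-branched, neopentyl-like aldehyde may be slow, its α-carbon may epimerise through the enamine, or the ortho-quinone methide may be captured by the neighbouring isopropenyl group in an intramolecular hetero-Diels–Alder reaction before hydride arrives. Fallback, setting out from 6 (isolated before the bifluoride treatment) and from alcohol 13, and rejoining at 16: an sp2–sp3 Negishi coupling that needs neither the aldehyde nor a quinone methide. Iodination of the last free ring position of 6 (NIS, MeCN, rt) gives the 8-iodo chromanone F2. An Appel reaction on 13 (I2, PPh3, imidazole, CH2Cl2) gives the iodomethylcyclobutane F3, and zinc insertion (Zn dust, LiCl, THF) gives the alkylzinc iodide F4. Coupling of F2 with F4 (Pd(OAc)2, 2-dicyclohexylphosphino-2′,6′-bis(dimethylamino)biphenyl, THF, rt; one extra equivalent of F4 for the chelated 5-OH), selective for C–I over C–Br, gives the coupled silyl ether F5. KHF2 in MeOH then gives 16.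

**Further compounds**

F1 | step 13 | lactol (cyclic hemiacetal of the C6 Michael adduct, closed through O5, both anomers, (S) at C1′) | C=C(C)[C@H]1C[C@@H](C[C@@]2(CC=C(C)C)C(=O)C4=C(OC(O)C[C@@H]4CCC)C3=C2O[C@H](C)[C@H](C)C3=O)C1(C)C
F0 | step 11 | none | none
F2 | step 10 | (2R,3S)-6-bromo-7-[(tert-butyldimethylsilyl)oxy]-5-hydroxy-8-iodo-2,3-dimethylchroman-4-one | CC(C)(C)[Si](C)(C)Oc1c(Br)c(O)c2c(c1I)O[C@H](C)[C@H](C)C2=O
F3 | step 10 | (1R,3R)-1-(iodomethyl)-2,2-dimethyl-3-(prop-1-en-2-yl)cyclobutane | C=C(C)[C@H]1C[C@@H](CI)C1(C)C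
F4 | step 10 | {[(1R,3R)-2,2-dimethyl-3-(prop-1-en-2-yl)cyclobutyl]methyl}zinc iodide | C=C(C)[C@H]1C[C@@H](C[Zn]I)C1(C)C
F5 | step 10 | (2R,3S)-6-bromo-7-[(tert-butyldimethylsilyl)oxy]-8-{[(1S,3R)-2,2-dimethyl-3-(prop-1-en-2-yl)cyclobutyl]methyl}-5-hydroxy-2,3-dimethylchroman-4-one | C=C(C)[C@H]1C[C@@H](Cc2c(O[Si](C)(C)C(C)(C)C)c(Br)c(O)c3c2O[C@H](C)[C@H](C)C3=O)C1(C)C
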